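**Retrosynthetic overview**

1. Target 10 comes from its bis-silyl ether 9 by desilylation; the benzene ring (ring A) is bought with the acetyl group already on it.
2. The pyranone ring (ring B: O1–C2–C3–C4–C4a–C8a) is the only ring formed; it is opened at the C2–C3 bond, which leads back to the open-chain aryl diazomethyl ketone 8 carrying a plain hexadecyl ether.
3. Enabling feature: the ring oxygen O1 is bonded to C2, so in the open precursor C2 is an ether OCH2 with hydridic C–H bonds, and it lies 1,6 to the carbene carbon C3 along C4, C4a, C8a and O1 of the aryl ketone. One enantioselective rhodium-carbene C–H insertion therefore forms the C–C bond, closes ring B and sets C2.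
4. 8 comes from methyl ketone 6 by diazo transfer; 6 comes from 2',6'-dihydroxyacetophenone 1 by mono-O-hexadecylation, Elbs para-hydroxylation and bis-silylation.

Key step: step 5

Assumption: the target is (R) at C2, as drawn; the sense of induction of Rh2(PTTL)4 on this substrate cannot be predicted with confidence, so the route is written for whichever catalyst enantiomer favours the (R)-chromanone in a test run.

**Step 1**
Reactants: 1 2',6'-dihydroxyacetophenone; 2 1-bromohexadecane
Product: 3 1-[2-(hexadecyloxy)-6-hydroxyphenyl]ethanone
Conditions: K2CO3 (1.05 equiv), 2 (1.0 equiv), acetone, reflux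
Reagents that add atoms: 1-bromohexadecane (compound 2), CCCCCCCCCCCCCCCCBr
Why: Williamson ether synthesis, in which the hydroxyl left after the first alkylation is locked in a strong hydrogen bond to the acetyl carbonyl and is far less nucleophilic, so one equivalent of bromide should give the mono-ether selectively.

**Step 2**
Reactants: 3 1-[2-(hexadecyloxy)-6-hydroxyphenyl]ethanone
Product: 5 1-[2-(hexadecyloxy)-3,6-dihydroxyphenyl]ethanone, via aryl sulfate potassium salt 4 (not isolated)
Conditions: K2S2O8, aq KOH/pyridine, 5–20 °C; then 2 M HCl, 70 °C, under N2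
Reagents that add atoms: potassium peroxodisulfate, [K+].[K+].[O-]S(=O)(=O)OOS(=O)(=O)[O-]
Why: Elbs persulfate oxidation, in which the phenoxide attacks the peroxide oxygen through its para carbon (the position next to the hexadecyloxy group) to give aryl sulfate 4, which acid hydrolyses to the hydroquinone; pyridine as co-solvent is meant to keep the long-chain phenoxide in solution.

**Step 3**
Reactants: 5 1-[2-(hexadecyloxy)-3,6-dihydroxyphenyl]ethanone
Product: 6 1-[3,6-bis[(tert-butyldimethylsilyl)oxy]-2-(hexadecyloxy)phenyl]ethanone
Conditions: TBSCl (2.6 equiv), imidazole, DMAP (cat.), DMF, rt to 40 °C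
Reagents that add atoms: tert-butyldimethylsilyl chloride, CC(C)(C)[Si](C)(C)Cl
Why: standard imidazole-promoted O-silylation of phenols, with gentle warming and DMAP to bring the carbonyl-chelated hydroxyl to completion; silyl ethers are chosen because they carry no C–H bond α to oxygen and so cannot compete in step 5.

**Step 4**
Reactants: 6 1-[3,6-bis[(tert-butyldimethylsilyl)oxy]-2-(hexadecyloxy)phenyl]ethanone
Product: 8 1-[3,6-bis[(tert-butyldimethylsilyl)oxy]-2-(hexadecyloxy)phenyl]-2-diazoethanone, via trifluoroacetyl diketone 7 (not isolated)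
Conditions: LiN(SiMe3)2, THF, −78 °C; CF3CO2CH2CF3, −78 °C; aq NH4Cl; then MsN3, Et3N, H2O (1 equiv), MeCN, rt
Reagents that add atoms: 2,2,2-trifluoroethyl trifluoroacetate, O=C(OCC(F)(F)F)C(F)(F)F (its trifluoroacetyl group stays in 7 only); methanesulfonyl azide, CS(=O)(=O)N=[N+]=[N-]
Why: detrifluoroacetylative Regitz diazo transfer, in which the lithium enolate of the methyl ketone is trifluoroacetylated (Claisen-type) at −78 °C, cold enough to hold back silyl migration, and the activated 1,3-diketone 7 then takes up the diazo group from mesyl azide with loss of the trifluoroacetyl group.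

**Step 5**
Reactants: 8 1-[3,6-bis[(tert-butyldimethylsilyl)oxy]-2-(hexadecyloxy)phenyl]-2-diazoethanone
Product: 9 (R)-5,8-bis[(tert-butyldimethylsilyl)oxy]-2-pentadecylchroman-4-one
Conditions: Rh2(PTTL)4 (dirhodium tetrakis[N-phthaloyl-tert-leucinate], 1 mol %, using the enantiomer that gives the (R) product), CH2Cl2, slow addition of 8 (final about 0.01 M), 0 °C to rt, Ar
Reagents that add atoms: none
Why: Rh2(PTTL)4 decomposes the diazoketone with loss of N2 to an electrophilic rhodium carbene at the future C3, which inserts through a concerted, asynchronous, hydride-transfer-like three-centre transition state into one C–H bond of the hexadecyl OCH2 group (the future C2), forming the C2–C3 bond (enantioselective intramolecular rhodium-carbene C–H insertion). The closest known reaction type is the chiral dirhodium tetracarboxylate-catalysed cyclisation of 2-alkoxyaryl α-diazoketones to chroman-4-ones and, more widely, carbene insertion into C–H bonds α to an ether oxygen. Ring B (O1–C2–C3–C4–C4a–C8a) closes in the 1,6-insertion mode through a six-membered cyclic transition state in which C4, C4a, C8a and O1 are already held in place by the aryl ketone. The C2 stereocentre arises from differentiation of the two enantiotopic hydrogens of the OCH2 group and is controlled only by the chiral pocket that the four N-phthaloyl-tert-leucinate ligands build around the carbene-bearing rhodium, since the substrate has no stereocentre. The step needs site selectivity for this methylene and chemoselectivity for C–H insertion over oxonium ylide formation at O1 (followed by 1,2-shift or β-elimination), Wolff rearrangement and carbene dimerisation. These should be secured because the ether oxygen makes only this methylene hydridic and places it at the favoured distance, the other ortho oxygen carries a silyl group without an α-C–H bond, a primary alkyl group migrates poorly from an oxonium ylide, rhodium carboxylates favour insertion over ylide chemistry, and slow addition keeps the diazo concentration low.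

**Step 6**
Reactants: 9 (R)-5,8-bis[(tert-butyldimethylsilyl)oxy]-2-pentadecylchroman-4-one
Product: 10 (R)-5,8-dihydroxy-2-pentadecylchroman-4-one
Conditions: HF·pyridine, pyridine, THF, 0 °C to rt, Ar; pH 7 phosphate buffer work-up
Reagents that add atoms: none
Why: fluoride-driven cleavage of both aryl silyl ethers (strong Si–F bond) under buffered, mildly acidic conditions, which should avoid phenoxide or enolate formation and therefore retro-oxa-Michael ring opening, so the C2 configuration should be kept.

**Compound list**

1 | 2',6'-dihydroxyacetophenone | CC(=O)c1c(O)cccc1O | starting material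
2 | 1-bromohexadecane | CCCCCCCCCCCCCCCCBr | starting material
3 | 1-[2-(hexadecyloxy)-6-hydroxyphenyl]ethanone | CCCCCCCCCCCCCCCCOc1cccc(O)c1C(C)=O | intermediate
4 | potassium 3-acetyl-2-(hexadecyloxy)-4-hydroxyphenyl sulfate (not isolated) | CCCCCCCCCCCCCCCCOc1c(OS(=O)(=O)[O-])ccc(O)c1C(C)=O.[K+] | intermediate
5 | 1-[2-(hexadecyloxy)-3,6-dihydroxyphenyl]ethanone | CCCCCCCCCCCCCCCCOc1c(O)ccc(O)c1C(C)=O | intermediate
6 | 1-[3,6-bis[(tert-butyldimethylsilyl)oxy]-2-(hexadecyloxy)phenyl]ethanone | CCCCCCCCCCCCCCCCOc1c(O[Si](C)(C)C(C)(C)C)ccc(O[Si](C)(C)C(C)(C)C)c1C(C)=O | intermediate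
7 | 1-[3,6-bis[(tert-butyldimethylsilyl)oxy]-2-(hexadecyloxy)phenyl]-4,4,4-trifluorobutane-1,3-dione (not isolated) | CCCCCCCCCCCCCCCCOc1c(O[Si](C)(C)C(C)(C)C)ccc(O[Si](C)(C)C(C)(C)C)c1C(=O)CC(=O)C(F)(F)F | intermediate
8 | 1-[3,6-bis[(tert-butyldimethylsilyl)oxy]-2-(hexadecyloxy)phenyl]-2-diazoethanone | CCCCCCCCCCCCCCCCOc1c(O[Si](C)(C)C(C)(C)C)ccc(O[Si](C)(C)C(C)(C)C)c1C(=O)C=[N+]=[N-] | intermediate
9 | (R)-5,8-bis[(tert-butyldimethylsilyl)oxy]-2-pentadecylchroman-4-one | CCCCCCCCCCCCCCC[C@@H]1CC(=O)c2c(O[Si](C)(C)C(C)(C)C)ccc(O[Si](C)(C)C(C)(C)C)c2O1 | intermediate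
10 | (R)-5,8-dihydroxy-2-pentadecylchroman-4-one | CCCCCCCCCCCCCCC[C@@H]1CC(=O)c2c(O)ccc(O)c2O1 | target

Total step count: 6. Longest linear sequence: 6 steps.

**Steps most likely to fail**

1. Step 5. The chiral catalyst may discriminate poorly between the two enantiotopic C–H bonds of the OCH2 group with this acceptor-only carbene, so that the chromanone forms with insufficient enantiomeric purity. The fallback sets out from 8 and separates ring closure from stereocontrol. Cyclisation of 8 with achiral Rh2(OAc)4 (CH2Cl2, rt) should give racemic 5,8-bis[(tert-butyldimethylsilyl)oxy]-2-pentadecylchroman-4-one F1. Dehydrogenation of this with 2-iodoxybenzoic acid (DMSO, 70 °C) should give 5,8-bis[(tert-butyldimethylsilyl)oxy]-2-pentadecyl-4H-chromen-4-one F2. Copper hydride-catalysed asymmetric conjugate reduction of the chromone (Cu(OAc)2, DTBM-SEGPHOS in the enantiomeric form that delivers hydride to the required face, (EtO)2MeSiH, t-BuOH, toluene, 0 °C) then comes back to the route at 9.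

2. Step 2. Para-sulfation by persulfate may be slow or incomplete because the long-chain phenoxide aggregates in aqueous alkali, and the hydroquinone may be over-oxidised during the acid hydrolysis. The fallback sets out from 3 and goes through the quinone oxidation level. Teuber oxidation with Fremy's salt, ON(SO3K)2 (CH2Cl2/aq KH2PO4, phase-transfer catalyst Bu4NHSO4, rt), should give 2-acetyl-3-(hexadecyloxy)cyclohexa-2,5-diene-1,4-dione F3. Reduction with Na2S2O4 (EtOAc/H2O, rt) comes back to the route at 5.

3. Step 4. The ortho silyl group may migrate from the phenol oxygen to the enolate oxygen, or a silyl ether may be lost in the aqueous amine of the transfer stage, so the diazoketone is formed incompletely. The fallback sets out from 6 and avoids enolate chemistry. Condensation with N,N-dimethylformamide dimethyl acetal (toluene, 90 °C) should give (E)-1-[3,6-bis[(tert-butyldimethylsilyl)oxy]-2-(hexadecyloxy)phenyl]-3-(dimethylamino)prop-2-en-1-one F4. Deformylative diazo transfer to this enaminone with p-toluenesulfonyl azide (MeCN, rt to 40 °C) comes back to the route at 8.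

**Further compounds**

F1 | step 5 | racemic 5,8-bis[(tert-butyldimethylsilyl)oxy]-2-pentadecylchroman-4-one | CCCCCCCCCCCCCCCC1CC(=O)c2c(O[Si](C)(C)C(C)(C)C)ccc(O[Si](C)(C)C(C)(C)C)c2O1
F2 | step 5 | 5,8-bis[(tert-butyldimethylsilyl)oxy]-2-pentadecyl-4H-chromen-4-one | CCCCCCCCCCCCCCCC1=CC(=O)c2c(O[Si](C)(C)C(C)(C)C)ccc(O[Si](C)(C)C(C)(C)C)c2O1
F3 | step 2 | 2-acetyl-3-(hexadecyloxy)cyclohexa-2,5-diene-1,4-dione | CCCCCCCCCCCCCCCCOC1=C(C(C)=O)C(=O)C=CC1=O
F4 | step 4 | (E)-1-[3,6-bis[(tert-butyldimethylsilyl)oxy]-2-(hexadecyloxy)phenyl]-3-(dimethylamino)prop-2-en-1-one | CCCCCCCCCCCCCCCCOc1c(O[Si](C)(C)C(C)(C)C)ccc(O[Si](C)(C)C(C)(C)C)c1C(=O)/C=C/N(C)C
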